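**Retrosynthetic overview**
1. Acid 21 ⇐ tert-butyl ester 19 ⇐ Negishi union (C12–C13) of the zinc reagent from iodide 14 with the E enol tosylate 17, which already carries the acetoxymethyl group cis to the ester.
2. Decalone 13 (precursor of 14) ⇐ bicyclo[3.1.0]hexan-1-ol 12 in one oxidative radical cascade: enlargement of the cyclopentane to the cyclohexanone ring A, 6-endo closure of ring B, and formation of the exocyclic methylene.
3. 12 ⇐ silyl enol ether 10 (cyclopropanation) ⇐ asymmetric conjugate addition of Grignard reagent 8 (from 4-bromobut-1-yne by carboalumination/ethylene oxide) to 2,4,4-trimethylcyclopent-2-enone 7.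
4. Enabling feature (labdane numbering): the ring A carbonyl C2 is joined through the methylene C1 to the quaternary ring-fusion carbon C10. C2–C10 can therefore be the internal bond of a cyclopropanol with C1 as apex; its homolysis gives the six-membered ketone and a tertiary C10 radical next to C9 of ring B, whose neighbour C8 carries the 8(17)-methylene.
5. Ring order: purchased cyclopentane → cyclopropane (step 5) → ring A by enlargement and ring B by closure, both in step 6.

Key step: step 6

Remark: labdane numbering is used for the decalin (C2 = ring A carbonyl, C5/C10 = ring fusion, C9 = side-chain carbon, C17 = exocyclic methylene carbon), and the enantiomer of the ferrocenyl diphosphine in step 4 is assumed to be the one that delivers the (R) centre.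

Step 1
Reactants: 1 4-bromobut-1-yne
Product: 4 (3E)-6-bromo-4-methylhex-3-en-1-ol, via alkenyldimethylalane 2 (not isolated), via lithium alkenylalanate 3 (not isolated)
Conditions: Me3Al, Cp2ZrCl2 (25 mol %), CH2Cl2, 0 °C to rt; evaporate volatiles; n-BuLi, hexane/THF, −78 °C; ethylene oxide, −78 to 0 °C; 1 M HCl work-up
Reagents that add atoms: trimethylaluminium C[Al](C)C; ethylene oxide C1CO1
Why: Zirconium-catalysed Negishi carboalumination adds methyl and aluminium syn with aluminium on the terminal carbon, and the derived lithium alkenylalanate opens ethylene oxide with retention, so the E trisubstituted alkene (the future C8=C9 with C17 as its methyl) is fixed.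

Step 2
Reactants: 4 (3E)-6-bromo-4-methylhex-3-en-1-ol
Product: 5 (3E)-1-bromo-6-chloro-3-methylhex-3-ene
Conditions: PPh3, N-chlorosuccinimide, CH2Cl2, 0 °C to rt
Reagents that add atoms: N-chlorosuccinimide O=C1CCC(=O)N1Cl
Why: Appel-type chlorination replaces the primary hydroxyl by SN2 attack of chloride on the alkoxyphosphonium ion and should leave the alkyl bromide and the alkene untouched.

Step 3
Reactants: 6 2,4,4-trimethylcyclopentan-1-one
Product: 7 2,4,4-trimethylcyclopent-2-en-1-one
Conditions: IBX, DMSO/fluorobenzene, 70 °C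
Reagents that add atoms: none
Why: IBX dehydrogenation of a ketone to the enone can only desaturate the C2–C3 bond because C4 is quaternary, so a single enone should form.

Step 4
Reactants: 5 (3E)-1-bromo-6-chloro-3-methylhex-3-ene; 7 2,4,4-trimethylcyclopent-2-en-1-one
Product: 10 trimethyl({(3R)-3-[(3E)-6-chloro-3-methylhex-3-en-1-yl]-2,4,4-trimethylcyclopent-1-en-1-yl}oxy)silane, via Grignard reagent 8 (not isolated), via magnesium enolate 9 (not isolated)
Conditions: 5, Mg, Et2O, rt; added to 7, CuBr·SMe2 (5 mol %), (R)-1-[(S)-2-(diphenylphosphino)ferrocenyl]ethyldicyclohexylphosphine (6 mol %), t-BuOMe, −78 °C; then TMSCl, Et3N, DMPU, −78 to 0 °C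
Reagents that add atoms: chlorotrimethylsilane C[Si](C)(C)Cl
Why: Magnesium inserts selectively into the C–Br bond, and copper-catalysed asymmetric conjugate addition of the Grignard reagent (a reaction type known for 2-methylcyclopent-2-enone with ferrocenyl diphosphines) delivers the chain to one enantioface of the β-carbon and so sets the only stereocentre carried forward (R, the future C5), while O-silylation of the magnesium enolate fixes the tetrasubstituted enol ether regiospecifically.

Step 5
Reactants: 10 trimethyl({(3R)-3-[(3E)-6-chloro-3-methylhex-3-en-1-yl]-2,4,4-trimethylcyclopent-1-en-1-yl}oxy)silane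
Product: 12 (1S,4R,5S)-4-[(3E)-6-chloro-3-methylhex-3-en-1-yl]-3,3,5-trimethylbicyclo[3.1.0]hexan-1-ol, via siloxycyclopropane 11 (not isolated)
Conditions: Et2Zn (1.2 equiv), CH2I2 (1.2 equiv), CH2Cl2, 0 °C; then K2CO3 (cat.), MeOH, 0 °C
Reagents that add atoms: diiodomethane ICI
Why: Simmons–Smith cyclopropanation (Furukawa modification) should be much faster on the electron-rich silyl enol ether than on the isolated trisubstituted alkene when the carbenoid is limiting, and mild methanolysis frees the cyclopropanol; the two new cyclopropane centres (methylene expected anti to the side chain) are both erased in step 6, so their control is not needed.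

Step 6
Reactants: 12 (1S,4R,5S)-4-[(3E)-6-chloro-3-methylhex-3-en-1-yl]-3,3,5-trimethylbicyclo[3.1.0]hexan-1-ol
Product: 13 (4aR,8R,8aR)-8-(2-chloroethyl)-4,4,8a-trimethyl-7-methylideneoctahydronaphthalen-2(1H)-one
Conditions: manganese tris(pyridine-2-carboxylate) Mn(O2CC5H4N)3 (2.2 equiv), Cu(OAc)2 (20 mol %), degassed DMF, 0 °C to rt
Reagents that add atoms: none
Why: Ligand exchange gives an alkoxide of trivalent manganese, and inner-sphere one-electron oxidation cleaves the strained internal C2–C10 bond of the bicyclo[3.1.0]hexane, so the cyclopentane becomes the six-membered ring A ketone (C1, the former cyclopropane methylene, now lies between C2 and C10) and a tertiary β-keto radical appears at C10; this radical adds to C9 of the E trisubstituted alkene, and the tertiary C8 radical so formed is captured by divalent copper and loses a C17 hydrogen to give the exocyclic methylene, monovalent copper being reoxidised by the manganese reagent. The closest known reaction types are the ring-enlarging generation of β-keto radicals from bicyclic cyclopropanols with this manganese reagent, the ring-expansion/radical-cyclisation cascades of alkenyl-substituted bicyclic cyclopropanol silyl ethers under trivalent iron, and the oxidative radical polyene cyclisations with Mn(OAc)3/Cu(OAc)2, whose second ring closure passes through the same kind of C10 radical and ends in the same copper-mediated elimination. Ring A is not closed but enlarged by one carbon through β-scission, and ring B is closed in the 6-endo-trig radical mode (C10 to C9). The quaternary centre C10 is controlled by the existing C5 centre, because the chair transition state with the C5 hydrogen and the C10 methyl anti (trans ring fusion) is the unstrained one, and C9 is controlled by the E geometry of the alkene, which places the 2-chloroethyl arm equatorial and its hydrogen anti to the C10 methyl. The step needs cleavage of the internal and not the external cyclopropane bond (secured by the methyl at C10, which makes the ring-enlarged radical tertiary, and by re-closure of any external-bond radical into the same manifold), 6-endo and not 5-exo closure (secured by the methyl on C8), cyclisation before oxidation of the C10 radical (secured by keeping divalent copper catalytic) and elimination towards C17 (the unhindered methyl hydrogens are the ones reached in the syn elimination of the organocopper intermediate).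

Step 7
Reactants: 13 (4aR,8R,8aR)-8-(2-chloroethyl)-4,4,8a-trimethyl-7-methylideneoctahydronaphthalen-2(1H)-one
Product: 14 (4aR,8R,8aR)-8-(2-iodoethyl)-4,4,8a-trimethyl-7-methylideneoctahydronaphthalen-2(1H)-one
Conditions: NaI, acetone, reflux
Reagents that add atoms: sodium iodide [Na+].[I-]
Why: Finkelstein exchange is an SN2 displacement at the unhindered primary chloride, driven by precipitation of sodium chloride, and should not affect the ketone or the alkene.

Step 8
Reactants: 15 tert-butyl 4-chloro-3-oxobutanoate
Product: 16 tert-butyl 4-(acetyloxy)-3-oxobutanoate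
Conditions: KOAc, DMF, rt
Reagents that add atoms: potassium acetate CC(=O)[O-].[K+]
Why: SN2 displacement of the activated α-chloro ketone chloride by acetate installs the acetate of the target at the outset.

Step 9
Reactants: 16 tert-butyl 4-(acetyloxy)-3-oxobutanoate
Product: 17 tert-butyl (2E)-4-(acetyloxy)-3-{[(4-methylphenyl)sulfonyl]oxy}but-2-enoate
Conditions: TsCl, N-methylimidazole, Et3N, MeCN, 0 °C
Reagents that add atoms: 4-methylbenzenesulfonyl chloride Cc1ccc(cc1)S(Cl)(=O)=O
Why: Enol tosylation of a β-keto ester under non-chelating amine conditions is known to give the E enol tosylate, with the tosylate trans and the acetoxymethyl group cis to the ester, which is the geometry the target alkene needs after a retentive coupling.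

Step 10
Reactants: 14 (4aR,8R,8aR)-8-(2-iodoethyl)-4,4,8a-trimethyl-7-methylideneoctahydronaphthalen-2(1H)-one; 17 tert-butyl (2E)-4-(acetyloxy)-3-{[(4-methylphenyl)sulfonyl]oxy}but-2-enoate
Product: 19 tert-butyl (2Z)-3-[(acetyloxy)methyl]-5-[(1R,4aR,8aR)-5,5,8a-trimethyl-2-methylidene-7-oxodecahydronaphthalen-1-yl]pent-2-enoate, via alkylzinc iodide 18 (not isolated)
Conditions: 14, Zn dust, LiCl, THF, 40 °C; then 17, Pd(OAc)2 (3 mol %), 2-dicyclohexylphosphino-2′,6′-dimethoxybiphenyl (6 mol %), THF, rt
Reagents that add atoms: none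
Why: LiCl-promoted zinc insertion into the primary iodide tolerates the ketone, and Negishi coupling of the alkylzinc iodide with the activated enol tosylate under zerovalent palladium proceeds with retention of alkene geometry, so the new C12–C13 bond ends trans to the ester and the Z acetoxy enoate results.

Step 11
Reactants: 19 tert-butyl (2Z)-3-[(acetyloxy)methyl]-5-[(1R,4aR,8aR)-5,5,8a-trimethyl-2-methylidene-7-oxodecahydronaphthalen-1-yl]pent-2-enoate
Product: 21 (2Z)-3-[(acetyloxy)methyl]-5-[(1R,4aR,8aR)-5,5,8a-trimethyl-2-methylidene-7-oxodecahydronaphthalen-1-yl]pent-2-enoic acid, via trimethylsilyl ester 20 (not isolated)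
Conditions: TMSOTf, 2,6-lutidine, CH2Cl2, 0 °C; aqueous citric acid work-up
Reagents that add atoms: none
Why: Silyl-triflate cleavage of the tert-butyl ester (loss of 2-methylpropene, silyl ester hydrolysed on work-up) under buffered aprotic conditions should leave the acetate, the acid-sensitive exocyclic alkene and the Z enoate untouched, and any silyl enol ether formed at the ketone reverts on work-up.

**Compound list**
1 | 4-bromobut-1-yne | C#CCCBr | starting material
2 | [(1E)-4-bromo-2-methylbut-1-en-1-yl]dimethylalane | BrCC/C(C)=C/[Al](C)C | intermediate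
3 | lithium butyl[(1E)-4-bromo-2-methylbut-1-en-1-yl]dimethylalanate | [Li+].BrCC/C(C)=C/[Al-](C)(C)CCCC | intermediate
4 | (3E)-6-bromo-4-methylhex-3-en-1-ol | BrCC/C(C)=C/CCO | intermediate
5 | (3E)-1-bromo-6-chloro-3-methylhex-3-ene | BrCC/C(C)=C/CCCl | intermediate
6 | 2,4,4-trimethylcyclopentan-1-one (racemic) | CC1CC(C)(C)CC1=O | starting material
7 | 2,4,4-trimethylcyclopent-2-en-1-one | CC1=CC(C)(C)CC1=O | intermediate
8 | [(3E)-6-chloro-3-methylhex-3-en-1-yl]magnesium bromide | Br[Mg]CC/C(C)=C/CCCl | intermediate
9 | bromomagnesium (3R)-3-[(3E)-6-chloro-3-methylhex-3-en-1-yl]-2,4,4-trimethylcyclopent-1-en-1-olate | Br[Mg]OC1=C(C)[C@H](CC/C(C)=C/CCCl)C(C)(C)C1 | intermediate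
10 | trimethyl({(3R)-3-[(3E)-6-chloro-3-methylhex-3-en-1-yl]-2,4,4-trimethylcyclopent-1-en-1-yl}oxy)silane | C[Si](C)(C)OC1=C(C)[C@H](CC/C(C)=C/CCCl)C(C)(C)C1 | intermediate
11 | trimethyl({(1S,4R,5S)-4-[(3E)-6-chloro-3-methylhex-3-en-1-yl]-3,3,5-trimethylbicyclo[3.1.0]hexan-1-yl}oxy)silane (cyclopropane methylene anti to the side chain) | C[Si](C)(C)O[C@]12C[C@@]1(C)[C@H](CC/C(C)=C/CCCl)C(C)(C)C2 | intermediate
12 | (1S,4R,5S)-4-[(3E)-6-chloro-3-methylhex-3-en-1-yl]-3,3,5-trimethylbicyclo[3.1.0]hexan-1-ol | O[C@]12C[C@@]1(C)[C@H](CC/C(C)=C/CCCl)C(C)(C)C2 | intermediate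
13 | (4aR,8R,8aR)-8-(2-chloroethyl)-4,4,8a-trimethyl-7-methylideneoctahydronaphthalen-2(1H)-one | C=C1CC[C@@H]2C(C)(C)CC(=O)C[C@@]2(C)[C@@H]1CCCl | intermediate
14 | (4aR,8R,8aR)-8-(2-iodoethyl)-4,4,8a-trimethyl-7-methylideneoctahydronaphthalen-2(1H)-one | C=C1CC[C@@H]2C(C)(C)CC(=O)C[C@@]2(C)[C@@H]1CCI | intermediate
15 | tert-butyl 4-chloro-3-oxobutanoate | ClCC(=O)CC(=O)OC(C)(C)C | starting material
16 | tert-butyl 4-(acetyloxy)-3-oxobutanoate | CC(=O)OCC(=O)CC(=O)OC(C)(C)C | intermediate
17 | tert-butyl (2E)-4-(acetyloxy)-3-{[(4-methylphenyl)sulfonyl]oxy}but-2-enoate | CC(=O)OC/C(OS(=O)(=O)c1ccc(C)cc1)=C\C(=O)OC(C)(C)C | intermediate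
18 | {2-[(1R,4aR,8aR)-5,5,8a-trimethyl-2-methylidene-7-oxodecahydronaphthalen-1-yl]ethyl}zinc iodide | C=C1CC[C@@H]2C(C)(C)CC(=O)C[C@@]2(C)[C@@H]1CC[Zn]I | intermediate
19 | tert-butyl (2Z)-3-[(acetyloxy)methyl]-5-[(1R,4aR,8aR)-5,5,8a-trimethyl-2-methylidene-7-oxodecahydronaphthalen-1-yl]pent-2-enoate | C=C1CC[C@@H]2C(C)(C)CC(=O)C[C@@]2(C)[C@@H]1CC/C(=C/C(=O)OC(C)(C)C)COC(C)=O | intermediate
20 | trimethylsilyl (2Z)-3-[(acetyloxy)methyl]-5-[(1R,4aR,8aR)-5,5,8a-trimethyl-2-methylidene-7-oxodecahydronaphthalen-1-yl]pent-2-enoate | C=C1CC[C@@H]2C(C)(C)CC(=O)C[C@@]2(C)[C@@H]1CC/C(=C/C(=O)O[Si](C)(C)C)COC(C)=O | intermediate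
21 | (2Z)-3-[(acetyloxy)methyl]-5-[(1R,4aR,8aR)-5,5,8a-trimethyl-2-methylidene-7-oxodecahydronaphthalen-1-yl]pent-2-enoic acid | C=C1CC[C@@H]2C(C)(C)CC(=O)C[C@@]2(C)[C@@H]1CC/C(=C/C(=O)O)COC(C)=O | target

**Totals**
Total step count: 11 steps.
Longest linear sequence: 8 steps (steps 1, 2, 4, 5, 6, 7, 10, 11; 1 → 4 → 5 → 10 → 12 → 13 → 14 → 19 → 21).

**Steps most likely to fail**

Step 6. What may go wrong is that one-electron oxidation of the tertiary C10 radical (towards the ring-enlarged enone) outruns the 6-endo closure, or that the final elimination is not selective for the C17 hydrogens.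

Step 4. What may go wrong is slow or poorly face-selective conjugate addition at a β-carbon flanked by the α-methyl group and the gem-dimethyl carbon. The fallback sets out from 5 (as Grignard reagent 8) and uses commercial 4,4-dimethylcyclopent-2-en-1-one, whose α-carbon is unsubstituted. Copper-catalysed asymmetric conjugate addition under the same catalyst should give bromomagnesium (3S)-3-[(3E)-6-chloro-3-methylhex-3-en-1-yl]-4,4-dimethylcyclopent-1-en-1-olate F1. This is methylated in the same flask (MeI, DMPU) to the trans ketone (2S,3S)-3-[(3E)-6-chloro-3-methylhex-3-en-1-yl]-2,4,4-trimethylcyclopentan-1-one F2. Thermodynamic enol silylation (TMSCl, NaI, Et3N, MeCN) towards the more substituted side then comes back to the route at 10.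

Step 10. What may go wrong is ionisation of the allylic acetate (in 17 or in 19) by zerovalent palladium competing with oxidative addition into the C–OTs bond, followed by allylic alkylation by the zinc reagent. The fallback sets out from 14 (as zinc reagent 18) and couples a partner without an allylic ester. Claisen condensation of the lithium enolate of tert-butyl acetate with ethyl [(tert-butyldimethylsilyl)oxy]acetate should give tert-butyl 4-[(tert-butyldimethylsilyl)oxy]-3-oxobutanoate F3. E-selective tosylation as in step 9 gives tert-butyl (2E)-4-[(tert-butyldimethylsilyl)oxy]-3-{[(4-methylphenyl)sulfonyl]oxy}but-2-enoate F4. Negishi coupling with 18 gives tert-butyl (2Z)-3-{[(tert-butyldimethylsilyl)oxy]methyl}-5-[(1R,4aR,8aR)-5,5,8a-trimethyl-2-methylidene-7-oxodecahydronaphthalen-1-yl]pent-2-enoate F5. HF·pyridine/pyridine in THF at 0 °C, followed in the same flask by Ac2O/DMAP, converts F5 through tert-butyl (2Z)-3-(hydroxymethyl)-5-[(1R,4aR,8aR)-5,5,8a-trimethyl-2-methylidene-7-oxodecahydronaphthalen-1-yl]pent-2-enoate F6 into the acetate, which comes back to the route at 19.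

Further compounds
F1 | step 4 | bromomagnesium (3S)-3-[(3E)-6-chloro-3-methylhex-3-en-1-yl]-4,4-dimethylcyclopent-1-en-1-olate | Br[Mg]OC1=C[C@H](CC/C(C)=C/CCCl)C(C)(C)C1
F2 | step 4 | (2S,3S)-3-[(3E)-6-chloro-3-methylhex-3-en-1-yl]-2,4,4-trimethylcyclopentan-1-one | C[C@@H]1C(=O)CC(C)(C)[C@H]1CC/C(C)=C/CCCl
F3 | step 10 | tert-butyl 4-[(tert-butyldimethylsilyl)oxy]-3-oxobutanoate | CC(C)(C)[Si](C)(C)OCC(=O)CC(=O)OC(C)(C)C
F4 | step 10 | tert-butyl (2E)-4-[(tert-butyldimethylsilyl)oxy]-3-{[(4-methylphenyl)sulfonyl]oxy}but-2-enoate | CC(C)(C)[Si](C)(C)OC/C(OS(=O)(=O)c1ccc(C)cc1)=C\C(=O)OC(C)(C)C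
F5 | step 10 | tert-butyl (2Z)-3-{[(tert-butyldimethylsilyl)oxy]methyl}-5-[(1R,4aR,8aR)-5,5,8a-trimethyl-2-methylidene-7-oxodecahydronaphthalen-1-yl]pent-2-enoate | C=C1CC[C@@H]2C(C)(C)CC(=O)C[C@@]2(C)[C@@H]1CC/C(=C/C(=O)OC(C)(C)C)CO[Si](C)(C)C(C)(C)C
F6 | step 10 | tert-butyl (2Z)-3-(hydroxymethyl)-5-[(1R,4aR,8aR)-5,5,8a-trimethyl-2-methylidene-7-oxodecahydronaphthalen-1-yl]pent-2-enoate | C=C1CC[C@@H]2C(C)(C)CC(=O)C[C@@]2(C)[C@@H]1CC/C(=C/C(=O)OC(C)(C)C)CO
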